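## Structural features

The target is a flavanone: benzene ring A is fused along C4a–C8a to the oxygen heterocycle ring C (a chroman-4-one), and a 3,4-dimethoxyphenyl ring B is attached to C2 by a single bond. Ring A carries three adjacent methoxy groups at C5, C6 and C7 and one hydrogen at C8, a pattern that maps onto a symmetric, purchasable tetraoxygenated benzene. The only stereocentre is C2 (S, from O1 > C1' > C3 > H); it has no stereogenic neighbour, so the whole stereochemical task is absolute control at one carbon. That carbon is fragile: it is benzylic to an electron-rich ring, α to the ring oxygen and β to the ketone, so base opens ring C by a retro-oxa-Michael reaction and acid can ionise C2–O1, and either path racemises. The five aryl methyl ethers are robust except towards strong Lewis acids, which would cleave the 5-methoxy group next to the carbonyl. The real difficulty is therefore to create C2 enantioselectively while ring C is made, and then to install the C4 carbonyl without exposing C2 to base or strong acid. The key step exploits the fact that O1–C8a–C4a–C4 is the heterodiene of an ortho-quinone methide of ring A and C2–C3 is the vinyl group of a ring B styrene, so one [4+2] event forms O1–C2 and C3–C4, closes ring C and sets C2.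

## Logic of the disconnections

**9 to 8.** The C4=O π bond of 9 is taken back to the secondary carbinol of 8; no skeletal bond is cut. The β-aryloxy ketone is the one arrangement that lets C2 racemise by ring opening, so it should exist only in the final compound. The gain is that every earlier intermediate holds C2 as a plain benzylic ether. The forward step must be an oxidation that is neither basic nor strongly acidic; the configuration at C4 of 8 is irrelevant because it is erased.

**8 to 7.** The C4–O bond of 8 is replaced by C4–H, giving 7. C4 is the carbon that the cycloaddition delivers as a methylene, and it is benzylic to ring A, ortho to O1 and para to the 7-methoxy group, so its hydrogen is hydridic. The gain is that 7 has no function in ring C other than the ether and is exactly the cycloadduct. The forward step needs a hydride-abstracting oxidant that takes C4–H and not C2–H, and the cation must be trapped by water before it loses a proton from C3.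

**7 to 4 and 5.** C3–C4 and O1–C2 of 7 are cut together in a retro-hetero-Diels–Alder sense, giving heterodiene 6 and alkene 5; 6 cannot be stored and is traced to its hydrate 4. These are the only two bonds of ring C that join the ring A half to the ring B half. Cutting them removes the ring and the only stereocentre and leaves two achiral pieces of equal size. The forward step must form 6 in the presence of 5, outrun the self-reaction of 6, select one face of 5 with a catalyst that can bind only 6, and leave the new benzylic ether closed.

**4 to 3.** The carbinol C–H bond of 4 is removed to give the aldehyde of 3. The aldehyde is the stable, storable form of the C4 carbon, whereas 4 ionises easily. The gain is that the labile diol appears only just before it is used. The forward step needs a mild hydride source and a work-up without acid.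

**3 to 1.** The aryl–CHO bond of 3 (C4a–C4 of the target) is cut, through iminium salt 2, to 1. In 1 the two positions ortho to the hydroxyl are equivalent by symmetry and the para position is occupied, so electrophilic formylation can give only one aldehyde. The gain is that all ring A substituents are bought. The forward step must stop at mono-formylation, which the deactivating formyl group ensures.

## Other disconnections considered

**Alternative 1:** ring A is built from open chains, cutting C4a–C8a, C5–C6 and C8–C8a. In the forward key step, cyclobutenone A1 undergoes four-electron ring opening, adds [2+2] to ynol ether A2, reopens and closes in a six-electron electrocyclisation to give phenol A3. The end game would then be removal of the triethylsilyl group, Mitsunobu closure of O1–C2 with inversion (3R carbinol to 2S), removal of the triisopropylsilyl group and oxidation to 9.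
- In its favour: the substitution pattern of ring A is fixed by construction, C2 is set beforehand by reagent-controlled chemistry, and the C4 oxygen is already present, so no C–H oxidation is needed. On precedent and on the oxidation-state question it is better than the chosen plan.
- Against it here: ring A is available ready-made as 1, so building it gains nothing. A1 and A2 each need several steps, A2 carries two stereocentres of which one is later destroyed, two silyl groups must be put on and taken off, and the Mitsunobu step acts on an ionisable, electron-rich benzylic carbinol.
- Comparison: mechanistically the more secure route, equal to the chosen plan in the final oxidation, but at least twice as long and much less convergent.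

**Alternative 2:** three bonds around a one-carbon linchpin are cut: C4a–C4, C3–C4 and O1–C2. In the forward key step, iodophenol A4 adds oxidatively to zerovalent palladium formed from PdCl2(PPh3)2, carbon monoxide A5 inserts, alkyne A6 couples, and diethylamine induces 6-endo closure to flavone A7. An enantioselective reduction of the C2=C3 bond of A7 would then give 9.
- In its favour: three simple components, a well-known reaction class, and a flat, robust aromatic product with no acid-labile benzylic ether. With iodination of 1, the annulation and the reduction it needs three operations against five, so it is better on step count, and it is equal in convergence.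
- Against it here: the stereocentre must come from asymmetric 1,4-reduction of an electron-rich flavone with a 5-methoxy group, a poor acceptor. Such reductions tend to continue to the carbinol, which costs a reoxidation, and basic conditions endanger the product. The 5-exo closure competes, the iodide is flanked by two oxygen substituents, and a toxic gas is needed.
- Comparison: the uncertainty moves from the ring-forming step to the reduction. The chosen plan sets C2 in the same event that joins the halves and needs no transition metal.

**Alternative 3:** only O1–C8a is cut. In the forward key step, the C2 hydroxyl of bromo diol A8 couples with the aryl bromide under Pd(OAc)2, a bulky biarylphosphine and Cs2CO3 to give flavan-4-ol A9. Oxidation of A9, one of the epimers of 8, would give 9.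
- In its favour: the C2–O bond is not touched, so a stereocentre set by well-understood aldol and reduction chemistry is carried over with retention. The C4 oxygen is present from the start, and only the C2 hydroxyl can reach the bromide. On stereochemical security and precedent it is better than the chosen plan, and the final oxidation is the same operation as step 5.
- Against it here: A8 needs about five or six steps and has two stereocentres, one of which is made only to be destroyed. C–O reductive elimination on an electron-rich arene is slow, and β-hydride elimination from the secondary alkoxide competes.
- Comparison: safer in stereochemistry, equal in the end game, but two to three steps longer and less atom-economical.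

Key step: step 3

Remark: which antipode of the phosphoric acid leads to the 2S series cannot be derived from first principles for this new substrate pair; the route is written for the antipode that does, to be fixed in the first screening run.

Remark: the configurations were checked. S at C2 of the flavan 7 and S at C2 of the flavanone 9 describe the same spatial arrangement, and no structure needed correction. The precursor 4 is kept unprotected because both hydroxyls dock on the catalyst; the improvements are operational (fresh preparation, slow addition into excess 5, neutral buffered oxidation).

## Route

Step 1
Reactants: 1 3,4,5-trimethoxyphenol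
Product: 3 6-hydroxy-2,3,4-trimethoxybenzaldehyde, via aryl iminium chloride 2 (not isolated)
Conditions: POCl3 (1.3 equiv), DMF, 0 °C to rt; then H2O, 50 °C
Reagents that add atoms: N,N-dimethylformamide, CN(C)C=O; water, O
Why: Vilsmeier–Haack formylation; the chloroiminium ion attacks ortho to the hydroxyl and para to a methoxy group, the two ortho positions of 1 are equivalent and the para position is blocked, so only one aldehyde can form. The formyl group deactivates the ring against a second attack, and aqueous hydrolysis of 2 (and of any aryl formate) releases 3.

Step 2
Reactants: 3 6-hydroxy-2,3,4-trimethoxybenzaldehyde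
Product: 4 2-(hydroxymethyl)-3,4,5-trimethoxyphenol
Conditions: NaBH4 (1.0 equiv), THF/MeOH (4:1), 0 °C; pH 7 phosphate buffer work-up, used crude
Reagents that add atoms: none
Why: Borohydride reduction of an aryl aldehyde. It is kept cold and worked up at neutral pH because this electron-rich ortho-hydroxybenzyl alcohol ionises easily, and 4 is carried on at once without chromatography on acidic silica.

Step 3
Reactants: 4 2-(hydroxymethyl)-3,4,5-trimethoxyphenol; 5 3,4-dimethoxystyrene
Product: 7 (2S)-2-(3,4-dimethoxyphenyl)-5,6,7-trimethoxychromane, via ortho-quinone methide 6 (not isolated)
Conditions: TRIP phosphoric acid (3,3'-bis(2,4,6-triisopropylphenyl)-1,1'-binaphthyl-2,2'-diyl hydrogen phosphate, 10 mol%), 4 Å MS, toluene, −20 °C; 4 added by syringe pump over 8 h to 5 (3 equiv) and catalyst; Et3N quench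
Reagents that add atoms: none
Why: Proposed new method: the phosphoric acid is expected to dehydrate 4, whose benzylic carbon is activated by the ortho-hydroxyl, ortho-methoxy and para-methoxy groups, to ortho-quinone methide 6, which is born hydrogen-bonded through its carbonyl oxygen to the chiral phosphate; the closest known reaction type is the chiral phosphoric acid-catalysed inverse-demand oxa-[4+2] cycloaddition of aryl-substituted ortho-quinone methides, formed in situ, with electron-rich alkenes (enamides, enol ethers, hydroxystyrenes), and what is new is the unsubstituted methide carbon together with a styrene that offers no hydrogen-bond donor. The terminal carbon of 5 attacks the methide carbon (C3–C4), positive charge develops at the benzylic carbon where the para-methoxy group of ring B absorbs it, and the phenolic oxygen then closes O1–C2. Ring C therefore closes by an asynchronous hetero-Diels–Alder event, which in its stepwise limit is a 6-exo-trig capture of a para-methoxybenzyl-type cation by the phenol oxygen. The polarity match of the electrophilic methide carbon and the nucleophilic terminal alkene carbon places the aryl group at C2, so regioselectivity is inherent. C2 is the only new stereocentre and is under catalyst control alone: the phosphate spans O1–H and the developing cation at C2, and the 2,4,6-triisopropylphenyl walls of the pocket leave one face of the alkene open to O1. The step needs chemoselectivity for the cross-reaction over attack of 6 on C6–H of 4 or C8–H of 7 and over self-dimerisation of 6, which slow addition of 4 into excess 5 should secure because 6 never accumulates. It also needs the benzylic C2–O1 bond of 7 to stay closed, which the weak acidity of the catalyst, the low temperature and the amine quench should secure.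

Step 4
Reactants: 7 (2S)-2-(3,4-dimethoxyphenyl)-5,6,7-trimethoxychromane
Product: 8 (2S)-2-(3,4-dimethoxyphenyl)-5,6,7-trimethoxychroman-4-ol (mixture of C4 epimers)
Conditions: DDQ (1.2 equiv), CH2Cl2/pH 7 phosphate buffer (10:1), 0 °C
Reagents that add atoms: water, O
Why: DDQ benzylic C–H oxidation by hydride abstraction, as in the C4 functionalisation of 5,7-dialkoxyflavans; ring A is the most electron-rich arene and the C4 cation is stabilised by O1 (ortho) and the 7-methoxy group (para). Water traps the cation to give both C4 epimers, which does not matter, and the buffer keeps 8 from re-ionising and eliminating; C2 is not touched.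

Step 5
Reactants: 8 (2S)-2-(3,4-dimethoxyphenyl)-5,6,7-trimethoxychroman-4-ol
Product: 9 (2S)-5,6,7,3',4'-pentamethoxyflavanone
Conditions: Dess–Martin periodinane (1.3 equiv), NaHCO3 (4 equiv), CH2Cl2, 0 °C to rt
Reagents that add atoms: none
Why: Dess–Martin oxidation of a secondary benzylic alcohol under buffered, non-basic conditions; both C4 epimers converge on the ketone. Without base there is no retro-oxa-Michael opening, so the 2S centre set in step 3 is carried through unchanged.

## Compound list

1 | 3,4,5-trimethoxyphenol | COc1cc(O)cc(OC)c1OC | starting material
2 | N-[(6-hydroxy-2,3,4-trimethoxyphenyl)methylidene]-N-methylmethanaminium chloride | C[N+](C)=Cc1c(O)cc(OC)c(OC)c1OC.[Cl-] | intermediate (not isolated)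
3 | 6-hydroxy-2,3,4-trimethoxybenzaldehyde | O=Cc1c(O)cc(OC)c(OC)c1OC | intermediate
4 | 2-(hydroxymethyl)-3,4,5-trimethoxyphenol | COc1cc(O)c(CO)c(OC)c1OC | intermediate
5 | 3,4-dimethoxystyrene (4-ethenyl-1,2-dimethoxybenzene) | C=Cc1ccc(OC)c(OC)c1 | starting material
6 | 3,4,5-trimethoxy-6-methylidenecyclohexa-2,4-dien-1-one | C=C1C(=O)C=C(OC)C(OC)=C1OC | intermediate (not isolated)
7 | (2S)-2-(3,4-dimethoxyphenyl)-5,6,7-trimethoxychromane | COc1ccc([C@@H]2CCc3c(cc(OC)c(OC)c3OC)O2)cc1OC | intermediate
8 | (2S)-2-(3,4-dimethoxyphenyl)-5,6,7-trimethoxychroman-4-ol, mixture of C4 epimers | COc1ccc([C@@H]2CC(O)c3c(cc(OC)c(OC)c3OC)O2)cc1OC | intermediate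
9 | (2S)-5,6,7,3',4'-pentamethoxyflavanone | COc1ccc([C@@H]2CC(=O)c3c(cc(OC)c(OC)c3OC)O2)cc1OC | target

## Step count and least certain steps

Total step count: 5. Longest linear sequence: 5 steps (1 to 9); 5 is purchased and enters in step 3.

**Step 3 (key step).** The most likely failure is poor facial selectivity, because the styrene is held by no second contact to the catalyst. Next come self-condensation of the quinone methide with the electron-rich arene positions, and erosion of enantiomeric purity by re-ionisation of the benzylic C2–O1 bond under the acid. The fallback uses known chemistry, sets out from 3 and returns to the route at 7. Claisen–Schmidt condensation of 3 with 3',4'-dimethoxyacetophenone (KOH, EtOH) should give (E)-1-(3,4-dimethoxyphenyl)-3-(6-hydroxy-2,3,4-trimethoxyphenyl)prop-2-en-1-one F1. Hydrogenation of the alkene (H2, Pd/C, EtOAc, one equivalent) gives 1-(3,4-dimethoxyphenyl)-3-(6-hydroxy-2,3,4-trimethoxyphenyl)propan-1-one F2. Noyori asymmetric transfer hydrogenation with RuCl[(R,R)-TsDPEN](p-cymene) and HCO2H/Et3N gives 2-[(3R)-3-(3,4-dimethoxyphenyl)-3-hydroxypropyl]-3,4,5-trimethoxyphenol F3, the R configuration being expected by analogy with acetophenone-type ketones. Mitsunobu cyclisation (PPh3, DIAD, THF, 0 °C) then closes O1–C2 with inversion and delivers 7.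

**Step 4.** The most likely failure is loss of site selectivity: hydride abstraction at C2, which is a dimethoxybenzyl ether-type C–H. The second is elimination of the C4 cation towards the 3,4-alkene followed by further oxidation. Either would destroy the stereocentre, and the missing C3 substituent makes elimination easier than in the flavan-3-ol series. The fallback abandons late C–H oxidation, sets out from 1 and returns at 9. C-acetylation of 1 (AcOH, BF3·OEt2, 90 °C) gives 1-(6-hydroxy-2,3,4-trimethoxyphenyl)ethan-1-one F4. Condensation with DMF dimethyl acetal gives (E)-3-(dimethylamino)-1-(6-hydroxy-2,3,4-trimethoxyphenyl)prop-2-en-1-one F5. Acid (HCl, CH2Cl2) closes it to 5,6,7-trimethoxy-4H-chromen-4-one F6. Asymmetric conjugate addition of 3,4-dimethoxyphenylboronic acid, catalysed by Pd(OCOCF3)2 and a chiral tert-butyl pyridine-oxazoline ligand (NH4PF6, H2O, 1,2-dichloroethane, 60 °C), then sets C2 and gives 9 directly; the ligand antipode is chosen for the 2S series.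

**Step 2.** The most likely failure is ionisation of the benzylic alcohol during reduction, work-up or storage, leading to over-reduction to the methyl compound or to self-condensation, because the benzylic cation is stabilised by three ortho and para oxygens. The fallback avoids the aldehyde, sets out from 1 and returns at 4. Heating 1 with phenylboronic acid and paraformaldehyde (catalytic propionic acid, toluene, water removal) should give the storable 5,6,7-trimethoxy-2-phenyl-4H-1,3,2-benzodioxaborinine F7, in which the boron template delivers one formaldehyde unit to one ortho position. Transesterification with propane-1,3-diol just before step 3 releases 4.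

**Step 5.** The most likely failure is racemisation at C2 by reversible ring opening if the medium turns basic, or acid-induced dehydration of the carbinol before it is oxidised. The fallback sets out from 7 and returns at 9: 7 is treated with excess DDQ (2.5 equiv) in wet dioxane, so that the carbinol formed in the flask loses a second hydride from C4 to the quinone and is never isolated. This fallback makes no new compound (F0).

## Further compounds

F1 | step 3 | (E)-1-(3,4-dimethoxyphenyl)-3-(6-hydroxy-2,3,4-trimethoxyphenyl)prop-2-en-1-one | COc1ccc(C(=O)/C=C/c2c(O)cc(OC)c(OC)c2OC)cc1OC
F2 | step 3 | 1-(3,4-dimethoxyphenyl)-3-(6-hydroxy-2,3,4-trimethoxyphenyl)propan-1-one | COc1ccc(C(=O)CCc2c(O)cc(OC)c(OC)c2OC)cc1OC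
F3 | step 3 | 2-[(3R)-3-(3,4-dimethoxyphenyl)-3-hydroxypropyl]-3,4,5-trimethoxyphenol | COc1ccc([C@H](O)CCc2c(O)cc(OC)c(OC)c2OC)cc1OC
F4 | step 4 | 1-(6-hydroxy-2,3,4-trimethoxyphenyl)ethan-1-one | CC(=O)c1c(O)cc(OC)c(OC)c1OC
F5 | step 4 | (E)-3-(dimethylamino)-1-(6-hydroxy-2,3,4-trimethoxyphenyl)prop-2-en-1-one | CN(C)/C=C/C(=O)c1c(O)cc(OC)c(OC)c1OC
F6 | step 4 | 5,6,7-trimethoxy-4H-chromen-4-one | COc1cc2occc(=O)c2c(OC)c1OC
F7 | step 2 | 5,6,7-trimethoxy-2-phenyl-4H-1,3,2-benzodioxaborinine | COc1cc2OB(c3ccccc3)OCc2c(OC)c1OC
F0 | step 5 | none | none
A1 | alternative 1 | 2,3-dimethoxycyclobut-2-en-1-one | COC1=C(OC)C(=O)C1
A2 | alternative 1 | (1R,3S)-1-(3,4-dimethoxyphenyl)-5-methoxy-1-(triethylsilyloxy)-3-(triisopropylsilyloxy)pent-4-yne | COC#C[C@@H](O[Si](C(C)C)(C(C)C)C(C)C)C[C@@H](O[Si](CC)(CC)CC)c1ccc(OC)c(OC)c1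
A3 | alternative 1 | 2-[(1S,3R)-3-(3,4-dimethoxyphenyl)-3-(triethylsilyloxy)-1-(triisopropylsilyloxy)propyl]-3,4,5-trimethoxyphenol | COc1c(OC)c(OC)cc(O)c1[C@@H](O[Si](C(C)C)(C(C)C)C(C)C)C[C@@H](O[Si](CC)(CC)CC)c1ccc(OC)c(OC)c1
A4 | alternative 2 | 2-iodo-3,4,5-trimethoxyphenol | COc1cc(O)c(I)c(OC)c1OC
A5 | alternative 2 | carbon monoxide | [C-]#[O+]
A6 | alternative 2 | 4-ethynyl-1,2-dimethoxybenzene | C#Cc1ccc(OC)c(OC)c1
A7 | alternative 2 | 5,6,7,3',4'-pentamethoxyflavone | COc1ccc(-c2cc(=O)c3c(cc(OC)c(OC)c3OC)o2)cc1OC
A8 | alternative 3 | (1S,3S)-1-(6-bromo-2,3,4-trimethoxyphenyl)-3-(3,4-dimethoxyphenyl)propane-1,3-diol | COc1ccc([C@@H](O)C[C@H](O)c2c(Br)cc(OC)c(OC)c2OC)cc1OC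
A9 | alternative 3 | (2S,4S)-2-(3,4-dimethoxyphenyl)-5,6,7-trimethoxychroman-4-ol | COc1ccc([C@@H]2C[C@H](O)c3c(cc(OC)c(OC)c3OC)O2)cc1OC
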